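The route rests on making the central C8–C8' bond between the two methyl-bearing carbons (lignan numbering: C7 bears the acetate and dimethoxyphenyl ring A; C7' is the CH2 on guaiacyl ring B). C8 lies alpha to C7, so a C7 ketone makes a C8 radical planar and stabilised. C8' adjoins benzylic C7', so it can be an alkenyl carbon conjugated with ring B. In one operation, hydrozirconation of an arylpropyne and nickel-catalysed stereoconvergent coupling with a racemic alpha-bromopropiophenone join both C6C3 halves, fix the E alkene and funnel both bromide enantiomers into (S)-C8. Catalyst-controlled hydrogenation and ketone reduction then set C8' and C7.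

Key step: step 4

Assumption: the (S,S)-bis(oxazoline) in step 4 is assigned by analogy with simple alpha-bromo aryl ketones. The enantiomer of the phosphinooxazoline that sets C8' as R is used in step 5. Both antipodes of each ligand are commercial, so the mirror-image ligand is used in step 4 if the sense of induction proves reversed.

Step 1
Reactants: 1 4-bromo-2-methoxyphenol
Product: 2 (4-bromo-2-methoxyphenoxy)triisopropylsilane
Conditions: TIPSCl, imidazole, DMF, rt
Reagents that add atoms: chlorotriisopropylsilane (TIPSCl), CC(C)[Si](Cl)(C(C)C)C(C)C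
Why: Imidazole-promoted O-silylation masks the acidic phenol against Cp2Zr(H)Cl and the later organometallic and acylation steps, and the bulky aryl TIPS ether can be removed at the end by fluoride without touching an acetate.

Step 2
Reactants: 2 (4-bromo-2-methoxyphenoxy)triisopropylsilane; 3 propyne
Product: 4 [2-methoxy-4-(prop-1-yn-1-yl)phenoxy]triisopropylsilane
Conditions: PdCl2(PPh3)2 (cat.), CuI (cat.), Et3N/DMF, sealed tube, 80 °C
Reagents that add atoms: none
Why: Sonogashira coupling of the aryl bromide with the terminal alkyne installs C7', C8' and C9' of ring B's side chain at the alkyne oxidation level, and no stereocentre is formed.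

Step 3
Reactants: 5 1-(3,4-dimethoxyphenyl)propan-1-one
Product: 6 rac-2-bromo-1-(3,4-dimethoxyphenyl)propan-1-one
Conditions: CuBr2 (2 equiv), EtOAc/CHCl3, reflux
Reagents that add atoms: CuBr2, Br[Cu]Br
Why: Alpha-bromination of an aryl ketone through its enol, in which heterogeneous CuBr2 halogenates the enolisable CH2 and spares electron-rich ring A, and the racemic nature of 6 is irrelevant because step 4 is stereoconvergent.

Step 4
Reactants: 4 [2-methoxy-4-(prop-1-yn-1-yl)phenoxy]triisopropylsilane; 6 rac-2-bromo-1-(3,4-dimethoxyphenyl)propan-1-one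
Product: 8 (2S,3E)-1-(3,4-dimethoxyphenyl)-4-[3-methoxy-4-(triisopropylsilyloxy)phenyl]-2,3-dimethylbut-3-en-1-one, via alkenylzirconocene chloride 7 (not isolated)
Conditions: Cp2Zr(H)Cl, THF, rt to 40 °C; then 6, NiCl2·glyme (5 mol %), (S,S)-Ph-BOX [2,2'-isopropylidenebis((4S)-4-phenyl-2-oxazoline), 6.5 mol %], DME/THF, 10 °C; quick filtration through deactivated silica
Reagents that add atoms: zirconocene chloride hydride Cp2Zr(H)Cl, [H][Zr](Cl)(C1C=CC=C1)C1C=CC=C1 (its Cp2ZrCl unit stands in 7 only; 8 keeps only the hydrogen)
Why: Syn-hydrozirconation of 4 puts zirconium on the less hindered, methyl-bearing alkyne carbon (future C8') and hydrogen on the benzylic carbon, which fixes the E geometry of 7; transmetalation to the bis(oxazoline)-bound nickel then gives an alkenyl complex of monovalent nickel that abstracts bromine from either enantiomer of 6 to give the same planar, carbonyl-stabilised C8 radical. Capture of this radical at nickel and reductive elimination from trivalent nickel form C8–C8' with retention of the alkene geometry. The closest known reaction type is the nickel/bis(oxazoline)-catalysed stereoconvergent Negishi-type alkenylation of racemic alpha-bromo aryl ketones with alkenylzirconium reagents. No ring is closed. The only new stereocentre, C8 (S), is controlled by the chiral ligand on nickel and not by the substrate, so both enantiomers of 6 should converge on one product. The step needs regioselective hydrometalation, secured by the aryl/methyl size difference and by equilibration of the alkenylzirconium isomers, and it needs the labile alpha-centre of a beta,gamma-unsaturated ketone to survive, secured by the base-free medium at 10 °C.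

Step 5
Reactants: 8 (2S,3E)-1-(3,4-dimethoxyphenyl)-4-[3-methoxy-4-(triisopropylsilyloxy)phenyl]-2,3-dimethylbut-3-en-1-one
Product: 9 (2S,3R)-1-(3,4-dimethoxyphenyl)-4-[3-methoxy-4-(triisopropylsilyloxy)phenyl]-2,3-dimethylbutan-1-one
Conditions: H2 (50 bar), [Ir(cod)(tBu-PHOX)]BArF (2 mol %, the enantiomer that delivers 9), CH2Cl2, rt
Reagents that add atoms: none
Why: Iridium–phosphinooxazoline asymmetric hydrogenation of a trisubstituted, aryl-conjugated E alkene adds H2 syn to the face chosen by the chiral N,P ligand and so sets C8' as R under catalyst control, while the base-free medium should leave the ketone, the silyl ether and C8 untouched and no acid-labile benzylic C–O bond is yet present.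

Step 6
Reactants: 9 (2S,3R)-1-(3,4-dimethoxyphenyl)-4-[3-methoxy-4-(triisopropylsilyloxy)phenyl]-2,3-dimethylbutan-1-one
Product: 10 (1R,2S,3R)-1-(3,4-dimethoxyphenyl)-4-[3-methoxy-4-(triisopropylsilyloxy)phenyl]-2,3-dimethylbutan-1-ol
Conditions: (S)-Me-CBS oxazaborolidine (0.3 equiv), BH3·SMe2, THF, −20 °C; MeOH, then aqueous work-up
Reagents that add atoms: none
Why: In this Corey–Bakshi–Shibata reduction the (S)-oxazaborolidine binds the ketone with ring A as the large group and delivers hydride to the face that gives the (R)-carbinol, so reagent control overrides the Felkin–Anh preference of C8 and should give the 7,8-syn alcohol.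

Step 7
Reactants: 10 (1R,2S,3R)-1-(3,4-dimethoxyphenyl)-4-[3-methoxy-4-(triisopropylsilyloxy)phenyl]-2,3-dimethylbutan-1-ol
Product: 11 (1R,2S,3R)-1-(3,4-dimethoxyphenyl)-4-[3-methoxy-4-(triisopropylsilyloxy)phenyl]-2,3-dimethylbutyl acetate
Conditions: Ac2O, Et3N, DMAP (cat.), CH2Cl2, 0 °C to rt
Reagents that add atoms: acetic anhydride, CC(=O)OC(C)=O
Why: DMAP-catalysed O-acylation proceeds with retention at C7, only the secondary alcohol reacts because the phenol is still silylated, and the basic medium avoids ionisation of the electron-rich benzylic position.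

Step 8
Reactants: 11 (1R,2S,3R)-1-(3,4-dimethoxyphenyl)-4-[3-methoxy-4-(triisopropylsilyloxy)phenyl]-2,3-dimethylbutyl acetate
Product: 12 (1R,2S,3R)-1-(3,4-dimethoxyphenyl)-4-(4-hydroxy-3-methoxyphenyl)-2,3-dimethylbutyl acetate (target)
Conditions: Bu4NF, AcOH (1:1), THF, 0 °C
Reagents that add atoms: none
Why: Fluoride-induced cleavage of the aryl silyl ether (desilylation), buffered with AcOH so that the liberated phenoxide is protonated at once, should neither transfer nor hydrolyse the acetate and involves no acid strong enough to ionise C7.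

Compound list
1 | 4-bromo-2-methoxyphenol | COc1cc(Br)ccc1O | starting material
2 | (4-bromo-2-methoxyphenoxy)triisopropylsilane | COc1cc(Br)ccc1O[Si](C(C)C)(C(C)C)C(C)C | intermediate
3 | propyne | CC#C | starting material
4 | [2-methoxy-4-(prop-1-yn-1-yl)phenoxy]triisopropylsilane | COc1cc(C#CC)ccc1O[Si](C(C)C)(C(C)C)C(C)C | intermediate
5 | 1-(3,4-dimethoxyphenyl)propan-1-one | CCC(=O)c1ccc(OC)c(OC)c1 | starting material
6 | rac-2-bromo-1-(3,4-dimethoxyphenyl)propan-1-one | CC(Br)C(=O)c1ccc(OC)c(OC)c1 | intermediate
7 | chlorobis(cyclopentadienyl){(1E)-1-[3-methoxy-4-(triisopropylsilyloxy)phenyl]prop-1-en-2-yl}zirconium | COc1cc(/C=C(\C)[Zr](Cl)(C2C=CC=C2)C2C=CC=C2)ccc1O[Si](C(C)C)(C(C)C)C(C)C | intermediate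
8 | (2S,3E)-1-(3,4-dimethoxyphenyl)-4-[3-methoxy-4-(triisopropylsilyloxy)phenyl]-2,3-dimethylbut-3-en-1-one | COc1cc(/C=C(\C)[C@H](C)C(=O)c2ccc(OC)c(OC)c2)ccc1O[Si](C(C)C)(C(C)C)C(C)C | intermediate
9 | (2S,3R)-1-(3,4-dimethoxyphenyl)-4-[3-methoxy-4-(triisopropylsilyloxy)phenyl]-2,3-dimethylbutan-1-one | COc1cc(C[C@@H](C)[C@H](C)C(=O)c2ccc(OC)c(OC)c2)ccc1O[Si](C(C)C)(C(C)C)C(C)C | intermediate
10 | (1R,2S,3R)-1-(3,4-dimethoxyphenyl)-4-[3-methoxy-4-(triisopropylsilyloxy)phenyl]-2,3-dimethylbutan-1-ol | COc1cc(C[C@@H](C)[C@H](C)[C@@H](O)c2ccc(OC)c(OC)c2)ccc1O[Si](C(C)C)(C(C)C)C(C)C | intermediate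
11 | (1R,2S,3R)-1-(3,4-dimethoxyphenyl)-4-[3-methoxy-4-(triisopropylsilyloxy)phenyl]-2,3-dimethylbutyl acetate | COc1cc(C[C@@H](C)[C@H](C)[C@@H](OC(C)=O)c2ccc(OC)c(OC)c2)ccc1O[Si](C(C)C)(C(C)C)C(C)C | intermediate
12 | (1R,2S,3R)-1-(3,4-dimethoxyphenyl)-4-(4-hydroxy-3-methoxyphenyl)-2,3-dimethylbutyl acetate | COc1cc(C[C@@H](C)[C@H](C)[C@@H](OC(C)=O)c2ccc(OC)c(OC)c2)ccc1O | target

Total step count: 8. Longest linear sequence: 7 (steps 1, 2, 4, 5, 6, 7, 8).

Steps most likely to fail

Step 4. Hydrozirconation of the internal alkyne may give a mixture of regioisomers. The alpha-branched alkenylzirconium may transmetalate to nickel slowly. Enantioselection may erode, or the product may slip into conjugation. In the fallback the same bond is made without asymmetric induction, and C8 is corrected afterwards through its acidity. The fallback sets out from 7 and 5 and comes back at 9.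
- Iodinolysis of 7 (I2, THF, 0 °C) gives the (E)-alkenyl iodide F1, which can be freed from any regioisomer by chromatography.
- Palladium-catalysed alpha-alkenylation of 5 with F1 (LiN(SiMe3)2, Pd(dba)2, P(t-Bu)3, toluene/THF, rt) gives the racemic beta,gamma-unsaturated ketone F2.
- Hydrogenation under the conditions of step 5 fixes C8' as R in both enantiomers and should give 9 beside its C8 epimer F3.
- The two diastereomers are separated, and F3 is re-equilibrated at C8 with DBU in warm toluene and recycled.

Step 5. The catalyst may show poor facial selectivity if the allylic C8 centre or coordination of the ketone opposes it. Conversion of the hindered alkene may be sluggish. The double bond may migrate toward the carbonyl with loss of C8. The fallback replaces catalyst control by substrate direction. It sets out from 8 and comes back at 9.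
- LiBH(s-Bu)3 (THF, −78 °C) reduces 8 under Felkin–Anh control, with the alkenyl group as the large substituent, to the 7,8-anti alkenol F4.
- Hydroxyl-directed hydrogenation with [Rh(nbd)(dppb)]BF4 (H2, 40 bar, CH2Cl2) should proceed through a chelate with ring A pseudo-equatorial and the oxygen gauche to the C8 hydrogen. This chelate exposes the alkene face that makes C8' R and gives the saturated alcohol F5.
- Dess–Martin oxidation of F5 returns 9.

Step 6. Facial selectivity may be poor because the oxazaborolidine has to tell ring A from a branched alkyl group while working against the Felkin–Anh bias. The fallback works with the substrate bias and then inverts C7. It sets out from 9 and comes back at 10.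
- LiBH(s-Bu)3 (THF, −78 °C) gives the Felkin–Anh (1S)-alcohol F5, the same compound as in the fallback for step 5.
- Mitsunobu inversion with 4-nitrobenzoic acid (PPh3, DIAD, toluene, 0 °C) gives the (1R)-4-nitrobenzoate F6.
- Brief methanolysis (K2CO3, MeOH, 0 °C), which the aryl TIPS ether should tolerate, gives 10.

Further compounds
F1 | step 4 | {4-[(1E)-2-iodoprop-1-en-1-yl]-2-methoxyphenoxy}triisopropylsilane | COc1cc(/C=C(\C)I)ccc1O[Si](C(C)C)(C(C)C)C(C)C
F2 | step 4 | rac-(3E)-1-(3,4-dimethoxyphenyl)-4-[3-methoxy-4-(triisopropylsilyloxy)phenyl]-2,3-dimethylbut-3-en-1-one | COc1cc(/C=C(\C)C(C)C(=O)c2ccc(OC)c(OC)c2)ccc1O[Si](C(C)C)(C(C)C)C(C)C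
F3 | step 4 | (2R,3R)-1-(3,4-dimethoxyphenyl)-4-[3-methoxy-4-(triisopropylsilyloxy)phenyl]-2,3-dimethylbutan-1-one | COc1cc(C[C@@H](C)[C@@H](C)C(=O)c2ccc(OC)c(OC)c2)ccc1O[Si](C(C)C)(C(C)C)C(C)C
F4 | step 5 | (1S,2S,3E)-1-(3,4-dimethoxyphenyl)-4-[3-methoxy-4-(triisopropylsilyloxy)phenyl]-2,3-dimethylbut-3-en-1-ol | COc1cc(/C=C(\C)[C@H](C)[C@H](O)c2ccc(OC)c(OC)c2)ccc1O[Si](C(C)C)(C(C)C)C(C)C
F5 | step 5 | (1S,2S,3R)-1-(3,4-dimethoxyphenyl)-4-[3-methoxy-4-(triisopropylsilyloxy)phenyl]-2,3-dimethylbutan-1-ol | COc1cc(C[C@@H](C)[C@H](C)[C@H](O)c2ccc(OC)c(OC)c2)ccc1O[Si](C(C)C)(C(C)C)C(C)C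
F6 | step 6 | (1R,2S,3R)-1-(3,4-dimethoxyphenyl)-4-[3-methoxy-4-(triisopropylsilyloxy)phenyl]-2,3-dimethylbutyl 4-nitrobenzoate | COc1cc(C[C@@H](C)[C@H](C)[C@@H](OC(=O)c3ccc(cc3)[N+](=O)[O-])c2ccc(OC)c(OC)c2)ccc1O[Si](C(C)C)(C(C)C)C(C)C
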